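## The problem

The target 18 is a linear tridepside: three 2,4-dioxygenated 6-methylbenzoate rings joined head to tail by two aryl ester bonds, with ring A carrying the methyl ester, ring B acylating the C4 oxygen of ring A and ring C acylating the C4 oxygen of ring B. It has no stereocentre; the only ones that appear in this plan, C1 and C6 of a temporarily saturated ring A, are erased again and have nothing to control. The real difficulty is chemoselectivity, because each acyl carbon sits between an ortho oxygen and an ortho methyl group, so esterification is slow, while the finished aryl esters are activated esters that exchange under basic or nucleophilic conditions. The free 2,4-dihydroxy-6-methylbenzoic acid units also lose CO2 easily. Four phenols have to end up free, and each ester must be placed on a para (C4) oxygen in the presence of an ortho (C2) oxygen. The acid components therefore need ortho-oxygen protection that comes off under neutral conditions, and the closing steps must avoid base, nucleophiles and strong acid. The feature that opens the route lies in ring A, whose C2 and C4 oxygens are 1,3-related while C1 bears the ester and C6 the methyl group, which is the skeleton of an acetoacetate joined to a crotonate. At the dihydro oxidation level this ring is a cyclohexane-1,3-dione whose C4 oxygen is an acidic, unhindered enol oxygen, while the C2 oxygen is tied up next to the ester-bearing C1.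

## Retrosynthesis

From target 18 back to tris(benzyl ether) 17. The three O–benzyl bonds on ring B (O2) and ring C (O2, O4) are removed last. Hydrogenolysis is the only deprotection that is neutral, free of nucleophiles and blind to aryl esters, which rules out acyl, silyl or methyl protection. Ring A needs no protecting group at all, because its C2 oxygen is a ketone until the penultimate step.

From phenol 17 back to enol ester 13. No skeletal bond is cut; two hydrogens are added back across C1–C6 of ring A. The phenolic ring becomes a 4-acyloxycyclohex-3-en-2-one with a β-keto ester at C1. Cutting the A–B ester at the aromatic stage instead is kept as a fallback and not as the main line. The forward reaction must dehydrogenate C1–C6 without touching a vinylogous anhydride, two depside esters and three benzyl ethers. The acidic C1 hydrogen makes this a directed reaction: selenium is placed at C1 to give selenide 14, and its selenoxide 15 leaves with the C6 hydrogen to give dienone 16, the keto tautomer of 17.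

From enol ester 13 back to dione 4 and acid 11. The enol ester C–O bond at O4 of ring A is cut, which splits the molecule into the nine-carbon dione 4 and the protected rings B–C acid 11, used as its chloride 12. This cut is preferred to cutting the B–C ester first because it is convergent: the precious fragment meets a cheap one late. It also uses the most acidic OH in the whole plan as the nucleophile. The forward reaction has to choose O4 over O2 and over C3.

From dione 4 back to esters 1 and 2. Ring A is opened at C1–C6 (Michael bond) and C3–C4 (Claisen bond), by way of the open-chain adduct 3. Both precursors are bulk esters, and the ring with all its substituents in place arises in one operation. The neighbouring cut, C1–C6 plus C2–C3 (a malonate with an enone), leads to the same dione 4 and is held in reserve. The forward reaction needs the doubly activated carbon of 1 as Michael donor and ring closure from the acetyl methyl group.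

From acid 11 back to aldehyde 10 and then to phenol 9. The carboxyl group of ring B is traced back to the formyl group of 10, and the O2 benzyl ether to the free chelated phenol of 9. The aldehyde is the simplest carboxyl surrogate that survives esterification and benzylation and is oxidised under buffered conditions. An ester protecting group would need a deprotection orthogonal to both benzyl ethers and aryl esters.

From ester 9 back to acid 7 and aldehyde 5. The B–C ester bond is cut between the C4 oxygen of ring B and the ring C carbonyl, and is made forward through chloride 8. Dihydroxy aldehyde 5 needs no protection here, because its O2 is chelated to the formyl group and its O4 is the more acidic, exposed phenol.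

From acid 7 back to aldehyde 6 and then to aldehyde 5. The ring C acid comes from the same aldehyde 5 by double benzylation to 6 and oxidation. One purchased aromatic compound therefore supplies both rings B and C.

## Roads not taken

Alternative 1: Ring C would be made last by an Alder–Rickert sequence. The cut runs through ring C bonds C1–C2 and C5–C6. The cyclic bis(silyloxy)diene A2 adds to the but-2-ynoate ester A3 of the rings A–B phenol; the bicyclo[2.2.2]octadiene then expels its two-carbon bridge, and desilylation gives tridepside A1, which has rings A and B as 2-O-benzyl ethers.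
- Merits: ring C appears with both phenols free and without benzyl groups of its own. The regiochemistry follows from the polarisation of A2. Aromatisation needs no oxidant.
- Where it beats the chosen plan: the ester is in place before the ring exists, so the question of which dione oxygen is acylated never arises.
- Weak points: A3 still has to be assembled by two conventional hindered esterifications, so the depside problem is not shortened. An aryl ynoate such as A3 is both an activated ester and a Michael acceptor. A but-2-ynoate is a sluggish dienophile, and the bridge extrusion needs strong heating of a compound with two exchange-prone aryl esters. A1 still needs a hydrogenolysis.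
- Balance: the chosen plan places its ring construction at the start, on bulk esters at the boiling point of methanol, and has a fallback that removes the regiochemical question.

Alternative 2: Ring B would be grown on the ring A oxygen. Thermal cycloreversion of diketo-dioxinone A5 releases the triketo acylketene A7. The C4 hydroxyl of methyl 2,4-dihydroxy-6-methylbenzoate A6 captures A7, and the resulting aryl 3,5,7-trioxooctanoate A8 closes by aldol condensation of its C2 onto the C7 ketone and dehydrates to didepside A4. A second round would add ring C.
- Merits: it is biomimetic and needs no phenol protection in principle.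
- Where it beats the chosen plan: it never has to esterify a 2,6-disubstituted benzoic acid, because the ester bond is made while the acyl group is still the unhindered ketene A7. In protecting-group economy and ideal step count it is the better plan.
- Weak points: A5 is a multistep building block and is needed twice. A7 is a free acylketene that can also dimerise or be captured by traces of water. A8 can fold in other ways, above all by lactonisation of an enol oxygen onto the aryl ester, which expels A6 as a good leaving group and gives a pyranone. In the second round the ketene must pick one of the three phenols of A4.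
- Balance: in the chosen plan every ester bond is made between preformed partners by a reaction with a single predictable outcome, and ring A is built instead of bought.

Alternative 3: The middle ring would be formed by a Diels–Alder reaction that joins the two ends. The silyl ketene acetal diene A10, which carries the ring C acyloxy group, adds to the but-2-ynoate A12 of the ring A phenol, forming ring B bonds C1–C2 and C5–C6. 1,4-Elimination of the ketal methoxy group aromatises ring B to give A9, the tridepside with ring C as its bis(benzyl ether).
- Merits: this is the most convergent of the four plans. The ring B phenol emerges free, and the regiochemistry is fixed by the ketene acetal.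
- Where it beats the chosen plan: convergence.
- Weak points: A10 has to come from γ-deprotonation and O-silylation of the enol ester A11, whose dienolate can attack its own aroyl group (O-to-C acyl shift). The acyloxy substituent makes A10 a poorer diene than a dialkoxy diene. The free chelated phenol of A12 would protonate the ketene acetal, so it needs a protecting group and further steps. A12 is again a labile aryl ynoate.
- Balance: the chosen plan uses only established reaction classes on isolable intermediates, with the one uncertain selectivity (O4 against O2) covered by a fallback.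

Key step: step 1

Assumption: aldehyde 5 is treated as purchasable. All ring A intermediates with sp3 centres are racemic and drawn as one enantiomer, and 4 is written as the diketone although it should exist largely as its 4-hydroxy enol.

## Route

Step 1
Reactants: 1 methyl acetoacetate; 2 methyl (E)-but-2-enoate
Product: 4 methyl trans-6-methyl-2,4-dioxocyclohexane-1-carboxylate (racemic), via Michael adduct 3 (not isolated)
Conditions: NaOMe (1.1 equiv), MeOH, reflux; then aq. HCl, 0 °C
Reagents that add atoms: none
Why: This is a Michael–Dieckmann (Michael–Claisen) annulation, the classical entry to dihydroresorcinol carboxylates: methoxide deprotonates C2 of 1 and the stabilised enolate adds to the β-carbon of 2, forming the ring A C1–C6 bond and giving 3. Under the equilibrating conditions a small share of 3 is deprotonated at the acetyl methyl group, and this enolate attacks the crotonate-derived ester carbonyl in a 6-exo-trig acyl substitution that forms C3–C4 and expels methoxide. The product is a vinylogous acid and is removed at once as its sodium enolate, which pulls both equilibria forward; cold acidification should free 4 without hydrolysis or decarboxylation of the β-keto ester. The regiochemistry is secured by ring size, since every other intramolecular acylation or aldol open to 3 would close a four-membered ring. C1 and C6 are new stereocentres; C1 is epimerisable between ketone and ester, so thermodynamic control should give the trans isomer with both substituents equatorial, as the racemate, and both centres are erased in step 8. Methoxide is matched to the two methyl esters so that ester exchange changes nothing.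

Step 2
Reactants: 5 2,4-dihydroxy-6-methylbenzaldehyde
Product: 6 2,4-bis(benzyloxy)-6-methylbenzaldehyde
Conditions: BnBr (2.3 equiv), K2CO3, DMF, 60 °C
Reagents that add atoms: benzyl bromide, BrCc1ccccc1
Why: Williamson etherification of both phenols; the chelated 2-OH needs the warm polar solvent, and the aldehyde has no enolisable position that could interfere.

Step 3
Reactants: 6 2,4-bis(benzyloxy)-6-methylbenzaldehyde
Product: 7 2,4-bis(benzyloxy)-6-methylbenzoic acid
Conditions: NaClO2, NaH2PO4, 2-methylbut-2-ene, t-BuOH–THF–H2O, rt
Reagents that add atoms: NaClO2 (sodium chlorite), [Na+].[O-]Cl=O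
Why: Pinnick oxidation; chlorous acid adds to the aldehyde and fragments to the acid, 2-methylbut-2-ene traps the hypochlorous acid so the electron-rich ring should not be chlorinated, and benzyl ethers are inert.

Step 4
Reactants: 7 2,4-bis(benzyloxy)-6-methylbenzoic acid; 5 2,4-dihydroxy-6-methylbenzaldehyde
Product: 9 4-formyl-3-hydroxy-5-methylphenyl 2,4-bis(benzyloxy)-6-methylbenzoate, via acid chloride 8 (not isolated)
Conditions: (COCl)2, cat. DMF, CH2Cl2, 0 °C to rt, evaporate; then 5 (1.1 equiv), Et3N, CH2Cl2, 0 °C to rt
Reagents that add atoms: none
Why: Acid chloride formation followed by phenol acylation; the 4-OH of 5 is para to the formyl group, unchelated and the more acidic phenol, whereas the 2-OH is held in a hydrogen bond to the aldehyde and flanked by it, so the hindered chloride should acylate O4 only.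

Step 5
Reactants: 9 4-formyl-3-hydroxy-5-methylphenyl 2,4-bis(benzyloxy)-6-methylbenzoate
Product: 10 3-(benzyloxy)-4-formyl-5-methylphenyl 2,4-bis(benzyloxy)-6-methylbenzoate
Conditions: BnBr, K2CO3, DMF, rt
Reagents that add atoms: benzyl bromide, BrCc1ccccc1
Why: Williamson etherification of the remaining chelated phenol; the aryl ester is di-ortho-substituted at its acyl carbon and should resist carbonate and phenoxide at room temperature.

Step 6
Reactants: 10 3-(benzyloxy)-4-formyl-5-methylphenyl 2,4-bis(benzyloxy)-6-methylbenzoate
Product: 11 2-(benzyloxy)-4-{[2,4-bis(benzyloxy)-6-methylbenzoyl]oxy}-6-methylbenzoic acid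
Conditions: NaClO2, NaH2PO4, 2-methylbut-2-ene, t-BuOH–THF–H2O, rt
Reagents that add atoms: NaClO2 (sodium chlorite), [Na+].[O-]Cl=O
Why: Pinnick oxidation under buffered, nearly neutral conditions that leave the aryl ester and the benzyl ethers untouched; this is the usual way to reveal a depside carboxyl group from an aldehyde.

Step 7
Reactants: 11 2-(benzyloxy)-4-{[2,4-bis(benzyloxy)-6-methylbenzoyl]oxy}-6-methylbenzoic acid; 4 methyl trans-6-methyl-2,4-dioxocyclohexane-1-carboxylate
Product: 13 methyl trans-4-({2-(benzyloxy)-4-{[2,4-bis(benzyloxy)-6-methylbenzoyl]oxy}-6-methylbenzoyl}oxy)-6-methyl-2-oxocyclohex-3-ene-1-carboxylate (racemic), via acid chloride 12 (not isolated)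
Conditions: (COCl)2, cat. DMF, CH2Cl2, 0 °C to rt, evaporate; then 4, Et3N (1.05 equiv), CH2Cl2, 0 °C; no DMAP
Reagents that add atoms: none
Why: O-Acylation of a cyclic 1,3-dione enolate with an acid chloride, the known route to 3-oxocyclohex-1-enyl esters; the anion of 4 is ambident over O2–C3–O4, and the bulky aroyl chloride should choose O4, flanked by the C3 and C5 hydrogens, over O2, which lies next to the ester-bearing C1 and near the C6 methyl group. Leaving out DMAP and cyanide avoids the O-to-C3 acyl shift, and the much less acidic C1 hydrogen of the product keeps one equivalent of base from acylating twice.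

Step 8
Reactants: 13 methyl trans-4-({2-(benzyloxy)-4-{[2,4-bis(benzyloxy)-6-methylbenzoyl]oxy}-6-methylbenzoyl}oxy)-6-methyl-2-oxocyclohex-3-ene-1-carboxylate
Product: 17 methyl 4-({2-(benzyloxy)-4-{[2,4-bis(benzyloxy)-6-methylbenzoyl]oxy}-6-methylbenzoyl}oxy)-2-hydroxy-6-methylbenzoate, via C1 selenide 14 (not isolated), via selenoxide 15 (not isolated), via dienone tautomer 16 (not isolated)
Conditions: PhSeCl, pyridine, CH2Cl2, 0 °C to rt; wash with 1 M HCl; then 30% H2O2, CH2Cl2, 0 °C to rt
Reagents that add atoms: none
Why: α-Selenenylation of a β-keto ester with the PhSeCl–pyridine complex, oxidation to the selenoxide and syn elimination, the standard dehydrogenation of β-dicarbonyl compounds; C1 is the only position between two carbonyl groups, and selenium should enter anti to the C6 methyl group and so cis to the C6 hydrogen, the only β-hydrogen available. The elimination can therefore only form C1=C6, the cross-conjugated dienone 16 tautomerises to the chelated phenol, and both stereocentres vanish.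

Step 9
Reactants: 17 methyl 4-({2-(benzyloxy)-4-{[2,4-bis(benzyloxy)-6-methylbenzoyl]oxy}-6-methylbenzoyl}oxy)-2-hydroxy-6-methylbenzoate
Product: 18 methyl 4-({4-[(2,4-dihydroxy-6-methylbenzoyl)oxy]-2-hydroxy-6-methylbenzoyl}oxy)-2-hydroxy-6-methylbenzoate (CNP0212402.0)
Conditions: H2 (1 atm), 10% Pd/C, EtOAc–THF, rt
Reagents that add atoms: none
Why: Catalytic hydrogenolysis of three aryl benzyl ethers under neutral conditions; aryl and methyl esters are not reduced, and no base or nucleophile is present that could cleave or shift the depside links.

## Compound list

1 | methyl acetoacetate (methyl 3-oxobutanoate) | COC(=O)CC(C)=O | starting material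
2 | methyl (E)-but-2-enoate (methyl crotonate) | C/C=C/C(=O)OC | starting material
3 | dimethyl 2-acetyl-3-methylpentanedioate (Michael adduct, mixture of diastereomers, not isolated) | COC(=O)CC(C)C(C(C)=O)C(=O)OC | intermediate
4 | methyl trans-6-methyl-2,4-dioxocyclohexane-1-carboxylate (racemic, one enantiomer drawn) | C[C@@H]1CC(=O)CC(=O)[C@H]1C(=O)OC | intermediate
5 | 2,4-dihydroxy-6-methylbenzaldehyde | Cc1cc(O)cc(O)c1C=O | starting material
6 | 2,4-bis(benzyloxy)-6-methylbenzaldehyde | Cc1cc(OCc2ccccc2)cc(OCc2ccccc2)c1C=O | intermediate
7 | 2,4-bis(benzyloxy)-6-methylbenzoic acid | Cc1cc(OCc2ccccc2)cc(OCc2ccccc2)c1C(=O)O | intermediate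
8 | 2,4-bis(benzyloxy)-6-methylbenzoyl chloride (not isolated) | Cc1cc(OCc2ccccc2)cc(OCc2ccccc2)c1C(Cl)=O | intermediate
9 | 4-formyl-3-hydroxy-5-methylphenyl 2,4-bis(benzyloxy)-6-methylbenzoate | Cc1cc(OC(=O)c2c(C)cc(OCc3ccccc3)cc2OCc2ccccc2)cc(O)c1C=O | intermediate
10 | 3-(benzyloxy)-4-formyl-5-methylphenyl 2,4-bis(benzyloxy)-6-methylbenzoate | Cc1cc(OC(=O)c2c(C)cc(OCc3ccccc3)cc2OCc2ccccc2)cc(OCc2ccccc2)c1C=O | intermediate
11 | 2-(benzyloxy)-4-{[2,4-bis(benzyloxy)-6-methylbenzoyl]oxy}-6-methylbenzoic acid | Cc1cc(OC(=O)c2c(C)cc(OCc3ccccc3)cc2OCc2ccccc2)cc(OCc2ccccc2)c1C(=O)O | intermediate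
12 | 2-(benzyloxy)-4-{[2,4-bis(benzyloxy)-6-methylbenzoyl]oxy}-6-methylbenzoyl chloride (not isolated) | Cc1cc(OC(=O)c2c(C)cc(OCc3ccccc3)cc2OCc2ccccc2)cc(OCc2ccccc2)c1C(Cl)=O | intermediate
13 | methyl trans-4-({2-(benzyloxy)-4-{[2,4-bis(benzyloxy)-6-methylbenzoyl]oxy}-6-methylbenzoyl}oxy)-6-methyl-2-oxocyclohex-3-ene-1-carboxylate (racemic, one enantiomer drawn) | C[C@@H]1CC(OC(=O)c2c(C)cc(OC(=O)c3c(C)cc(OCc4ccccc4)cc3OCc3ccccc3)cc2OCc2ccccc2)=CC(=O)[C@H]1C(=O)OC | intermediate
14 | methyl 4-(aroyloxy)-6-methyl-2-oxo-1-(phenylselanyl)cyclohex-3-ene-1-carboxylate, aroyl as in 13, selenium trans to the C6 methyl group (racemic, not isolated) | C[C@@H]1CC(OC(=O)c2c(C)cc(OC(=O)c3c(C)cc(OCc4ccccc4)cc3OCc3ccccc3)cc2OCc2ccccc2)=CC(=O)[C@]1([Se]c1ccccc1)C(=O)OC | intermediate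
15 | selenoxide of 14, mixture at selenium (not isolated) | C[C@@H]1CC(OC(=O)c2c(C)cc(OC(=O)c3c(C)cc(OCc4ccccc4)cc3OCc3ccccc3)cc2OCc2ccccc2)=CC(=O)[C@]1([Se](=O)c1ccccc1)C(=O)OC | intermediate
16 | methyl 4-(aroyloxy)-2-methyl-6-oxocyclohexa-1,4-diene-1-carboxylate, aroyl as in 13 (keto tautomer of 17, not isolated) | CC1=C(C(=O)OC)C(=O)C=C(OC(=O)c2c(C)cc(OC(=O)c3c(C)cc(OCc4ccccc4)cc3OCc3ccccc3)cc2OCc2ccccc2)C1 | intermediate
17 | methyl 4-({2-(benzyloxy)-4-{[2,4-bis(benzyloxy)-6-methylbenzoyl]oxy}-6-methylbenzoyl}oxy)-2-hydroxy-6-methylbenzoate | COC(=O)c1c(C)cc(OC(=O)c2c(C)cc(OC(=O)c3c(C)cc(OCc4ccccc4)cc3OCc3ccccc3)cc2OCc2ccccc2)cc1O | intermediate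
18 | methyl 4-({4-[(2,4-dihydroxy-6-methylbenzoyl)oxy]-2-hydroxy-6-methylbenzoyl}oxy)-2-hydroxy-6-methylbenzoate | COC(=O)c1c(C)cc(OC(=O)c2c(C)cc(OC(=O)c3c(C)cc(O)cc3O)cc2O)cc1O | target

## Step count and risks

Total step count: 9. Longest linear sequence: 8 steps (steps 2 to 9, from 5 through 6, 7, 9, 10, 11, 13 and 17 to 18). Step 1 is a one-step branch that joins at step 7.

Step 7 (enol acylation). The most likely failure is acylation at the wrong site: at O2 instead of O4, which would carry through to an isomeric depside, or at C3. The vinylogous anhydride could also transfer its acyl group during isolation. The fallback gives up the late aromatisation for this bond and makes the A–B ester on a phenol. It sets out from 4 and returns at 17, so steps 7 and 8 are both replaced. Treatment of 4 with three equivalents of bromine in acetic acid at room temperature should dehydrogenate the dione and brominate both free ring positions, giving methyl 3,5-dibromo-2,4-dihydroxy-6-methylbenzoate F1. Hydrogenolysis of the two aryl bromides (H2, Pd/C, NaOAc, MeOH) then gives methyl 2,4-dihydroxy-6-methylbenzoate F2. The unchelated 4-OH of F2 is acylated with chloride 12, made from 11 as in step 7, and triethylamine, with the 2-OH held by the ester, to give 17.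

Step 8 (selenenylation and selenoxide elimination). Three things could go wrong: selenium could enter cis to the C6 methyl group, which leaves no syn β-hydrogen and blocks the elimination; the cross-conjugated keto ester could enolise too slowly for the pyridine conditions; or the enol ester could be cleaved by peroxide before it is aromatic. The fallback replaces the syn elimination by a hydride abstraction that has no stereochemical requirement. It sets out from 13 and returns at 17. Silylation of 13 with chlorotrimethylsilane and triethylamine gives methyl 4-(aroyloxy)-6-methyl-2-[(trimethylsilyl)oxy]cyclohexa-1,3-diene-1-carboxylate F3. DDQ in dichloromethane at 0 °C should remove hydride from C6 and a proton from C5 to give the aryl silyl ether methyl 4-(aroyloxy)-6-methyl-2-[(trimethylsilyl)oxy]benzoate F4, which loses its silyl group on aqueous work-up to give 17.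

Step 1 (key step). The sequence could stall at the open-chain adduct 3 or revert by retro-Michael reaction while methoxide consumes the crotonate by conjugate addition. The β-keto ester could also be hydrolysed and decarboxylated if the acidification is not kept cold. The fallback closes the same ring through the other Claisen bond (C2–C3). It does not start from a numbered compound: it replaces 1 and 2 by two other purchased compounds and returns at 4. Dimethyl malonate F5 adds to (E)-pent-3-en-2-one F6 under NaOMe in methanol to give dimethyl 2-(4-oxopentan-2-yl)propanedioate F7. The methyl ketone enolate of F7 then attacks one malonate ester carbonyl (6-exo-trig) and gives 4 after acidification.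

Step 4 (selective esterification of 5). The hindered chloride could react so slowly that it is hydrolysed, or acylation could spill over to O2 and give the diester. The fallback removes the selectivity question by protecting before coupling. It sets out from 5 and returns at 10, so step 5 is no longer needed. Chloromethyl methyl ether and diisopropylethylamine should etherify only the unchelated phenol to give 2-hydroxy-4-(methoxymethoxy)-6-methylbenzaldehyde F8. Benzylation with benzyl bromide and K2CO3 gives 2-(benzyloxy)-4-(methoxymethoxy)-6-methylbenzaldehyde F9, and aqueous HCl in THF removes the acetal to give 2-(benzyloxy)-4-hydroxy-6-methylbenzaldehyde F10. Its single phenol is acylated with chloride 8 and triethylamine, now with catalytic DMAP, to give 10.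

## Further compounds

F1 | step 7 | methyl 3,5-dibromo-2,4-dihydroxy-6-methylbenzoate | COC(=O)c1c(C)c(Br)c(O)c(Br)c1O
F2 | step 7 | methyl 2,4-dihydroxy-6-methylbenzoate | COC(=O)c1c(C)cc(O)cc1O
F3 | step 8 | methyl 4-({2-(benzyloxy)-4-{[2,4-bis(benzyloxy)-6-methylbenzoyl]oxy}-6-methylbenzoyl}oxy)-6-methyl-2-[(trimethylsilyl)oxy]cyclohexa-1,3-diene-1-carboxylate (racemic, one enantiomer drawn) | C[C@@H]1CC(OC(=O)c2c(C)cc(OC(=O)c3c(C)cc(OCc4ccccc4)cc3OCc3ccccc3)cc2OCc2ccccc2)=CC(O[Si](C)(C)C)=C1C(=O)OC
F4 | step 8 | methyl 4-({2-(benzyloxy)-4-{[2,4-bis(benzyloxy)-6-methylbenzoyl]oxy}-6-methylbenzoyl}oxy)-6-methyl-2-[(trimethylsilyl)oxy]benzoate | COC(=O)c1c(C)cc(OC(=O)c2c(C)cc(OC(=O)c3c(C)cc(OCc4ccccc4)cc3OCc3ccccc3)cc2OCc2ccccc2)cc1O[Si](C)(C)C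
F5 | step 1 | dimethyl malonate | COC(=O)CC(=O)OC
F6 | step 1 | (E)-pent-3-en-2-one | C/C=C/C(C)=O
F7 | step 1 | dimethyl 2-(4-oxopentan-2-yl)propanedioate (racemic) | COC(=O)C(C(C)CC(C)=O)C(=O)OC
F8 | step 4 | 2-hydroxy-4-(methoxymethoxy)-6-methylbenzaldehyde | Cc1cc(OCOC)cc(O)c1C=O
F9 | step 4 | 2-(benzyloxy)-4-(methoxymethoxy)-6-methylbenzaldehyde | Cc1cc(OCOC)cc(OCc2ccccc2)c1C=O
F10 | step 4 | 2-(benzyloxy)-4-hydroxy-6-methylbenzaldehyde | Cc1cc(O)cc(OCc2ccccc2)c1C=O
A1 | alternative 1 | tridepside with rings A and B as 2-O-benzyl ethers and ring C free | COC(=O)c1c(C)cc(OC(=O)c2c(C)cc(OC(=O)c3c(C)cc(O)cc3O)cc2OCc2ccccc2)cc1OCc1ccccc1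
A2 | alternative 1 | 1,3-bis[(trimethylsilyl)oxy]cyclohexa-1,3-diene | C[Si](C)(C)OC1=CC(O[Si](C)(C)C)=CCC1
A3 | alternative 1 | methyl 2-(benzyloxy)-4-{[2-(benzyloxy)-4-(but-2-ynoyloxy)-6-methylbenzoyl]oxy}-6-methylbenzoate | CC#CC(=O)Oc1cc(C)c(C(=O)Oc2cc(C)c(C(=O)OC)c(OCc3ccccc3)c2)c(OCc2ccccc2)c1
A4 | alternative 2 | methyl 4-[(2,4-dihydroxy-6-methylbenzoyl)oxy]-2-hydroxy-6-methylbenzoate | COC(=O)c1c(C)cc(OC(=O)c2c(C)cc(O)cc2O)cc1O
A5 | alternative 2 | 6-(2,4-dioxopentyl)-2,2-dimethyl-4H-1,3-dioxin-4-one | CC(=O)CC(=O)CC1=CC(=O)OC(C)(C)O1
A6 | alternative 2 | methyl 2,4-dihydroxy-6-methylbenzoate | COC(=O)c1c(C)cc(O)cc1O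
A7 | alternative 2 | 3,5,7-trioxooct-1-en-1-one (triketo acylketene) | CC(=O)CC(=O)CC(=O)C=C=O
A8 | alternative 2 | 3-hydroxy-4-(methoxycarbonyl)-5-methylphenyl 3,5,7-trioxooctanoate | CC(=O)CC(=O)CC(=O)CC(=O)Oc1cc(C)c(C(=O)OC)c(O)c1
A9 | alternative 3 | tridepside with ring C as bis(benzyl ether) | COC(=O)c1c(C)cc(OC(=O)c2c(C)cc(OC(=O)c3c(C)cc(OCc4ccccc4)cc3OCc3ccccc3)cc2O)cc1O
A10 | alternative 3 | 4-methoxy-4-[(trimethylsilyl)oxy]buta-1,3-dien-2-yl 2,4-bis(benzyloxy)-6-methylbenzoate | C=C(OC(=O)c1c(C)cc(OCc2ccccc2)cc1OCc1ccccc1)C=C(OC)O[Si](C)(C)C
A11 | alternative 3 | methyl 3-{[2,4-bis(benzyloxy)-6-methylbenzoyl]oxy}but-2-enoate | COC(=O)C=C(C)OC(=O)c1c(C)cc(OCc2ccccc2)cc1OCc1ccccc1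
A12 | alternative 3 | methyl 4-(but-2-ynoyloxy)-2-hydroxy-6-methylbenzoate | CC#CC(=O)Oc1cc(C)c(C(=O)OC)c(O)c1
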